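A direct plan would join the four rings one bond at a time (ring A = the 1,4-phenylene, ring B = the phenol ring with the CH2CH2 bridge at C-1 and the ether oxygen at C-2, ring C = the 1,3-phenylene, ring D = the catechol ring with the carbinol carbon at C-1 and the ether oxygen at C-3) to the open bromo ketone A1, would close the 18-membered ring by arylation of its methyl ketone enolate at ring C to the macrocyclic ketone A2, would cleave the three methyl ethers with BBr3 to the ketone triphenol A3, and would reduce the C=O enantioselectively last.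
Weak point 1, the ring closure by enolate arylation: an entropically costly 18-membered closure through a short-lived aryl radical or aryl–metal species at millimolar dilution would sit at the end of the longest linear run, with reduction of the C–Br bond and intermolecular arylation as easy escapes.
Weak point 2, the global O-demethylation: three methyl ethers would be carried the whole way for a stage that builds nothing and exposes an enolisable α-aryl ketone to a strong Lewis acid.
Weak point 3, the last-step asymmetric transfer hydrogenation: the only stereocentre would be set on the most valuable intermediate, on a ketone deactivated by its para-phenol(ate), inside a macrocycle that may override the catalyst, with no later chance to raise the ee of a quinone-methide-prone carbinol.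

Retrosynthetic overview
The target is cut at both diaryl ether oxygens, the O between C-4 of ring A and C-3 of ring D and the O between C-2 of ring B and C-1 of ring C. These are the only links between its two C6–C2–C6 halves, the halves the liverwort presumably joins by phenol coupling.
The halves are the dihalo carbinol 7 (rings C and D, already (S)) and the bisphenol 13 (rings A and B). One flask forms both hindered C–O bonds and the 18-membered ring, which is closed at the ring B–ring C ether and not at a carbon bridge.
The stereocentre is set beforehand on the small acyclic ketone 6 by CBS reduction. Benzyl ethers are used throughout, so no enolate macrocyclisation, no BBr3 stage and no final asymmetric reduction is needed; one neutral hydrogenolysis ends the route.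
Key step: step 8

Remark: (3-bromobenzyl)zinc bromide 4 is assumed to be used as its commercial THF solution.

Step 1
Reactants: 1 5-iodovanillin (4-hydroxy-3-iodo-5-methoxybenzaldehyde)
Product: 2 3,4-dihydroxy-5-iodobenzaldehyde
Conditions: AlCl3, pyridine, CH2Cl2, reflux; aq HCl
Reagents that add atoms: none
Why: Chelation-assisted O-demethylation, in which the aluminium phenoxide of the free 4-OH activates only the neighbouring methyl ether for attack by pyridine, the standard way from 5-halovanillins to 5-halo catechol aldehydes.

Step 2
Reactants: 2 3,4-dihydroxy-5-iodobenzaldehyde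
Product: 3 3,4-bis(benzyloxy)-5-iodobenzaldehyde
Conditions: BnBr (2.3 equiv), K2CO3, DMF, 60 °C
Reagents that add atoms: benzyl bromide BrCc1ccccc1
Why: Twofold Williamson etherification of the catechol, which installs the only protecting group type of the route, removable at the end without acid or base.

Step 3
Reactants: 3 3,4-bis(benzyloxy)-5-iodobenzaldehyde, 4 (3-bromobenzyl)zinc bromide
Product: 6 1-[3,4-bis(benzyloxy)-5-iodophenyl]-2-(3-bromophenyl)ethanone, via racemic carbinol 5 (not isolated)
Conditions: 4 (1.3 equiv), MgCl2, THF, 0 °C → rt; aq NH4Cl; then Dess–Martin periodinane, CH2Cl2, rt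
Reagents that add atoms: none
Why: 1,2-Addition of a benzylic zinc reagent (activated by MgCl2), which leaves the C–I and C–Br bonds untouched, followed by Dess–Martin oxidation of the crude secondary benzylic alcohol to the aryl benzyl ketone.

Step 4
Reactants: 6 1-[3,4-bis(benzyloxy)-5-iodophenyl]-2-(3-bromophenyl)ethanone
Product: 7 (1S)-1-[3,4-bis(benzyloxy)-5-iodophenyl]-2-(3-bromophenyl)ethanol
Conditions: (R)-2-methyl-CBS-oxazaborolidine (15 mol%), BH3·SMe2, THF, −20 °C; MeOH
Reagents that add atoms: none
Why: Corey–Bakshi–Shibata reduction, in which the (R)-oxazaborolidine–borane complex binds the ketone with the aryl group as the large and the arylmethyl group as the small substituent and should give the (S)-carbinol, the same sense as acetophenone → (S)-1-phenylethanol with this catalyst (CH2Ar replaces CH3, same CIP order).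

Step 5
Reactants: 8 2,3-dihydroxybenzaldehyde
Product: 9 3-(benzyloxy)-2-hydroxybenzaldehyde
Conditions: NaH (2.1 equiv), DMSO, rt; BnBr (1.0 equiv); aq HCl
Reagents that add atoms: benzyl bromide BrCc1ccccc1
Why: Regioselective Williamson etherification of the dianion, whose 3-oxide is the more nucleophilic because the 2-oxide is conjugated with and chelated by the formyl group.

Step 6
Reactants: 10 4-hydroxybenzyl alcohol
Product: 11 (4-hydroxybenzyl)triphenylphosphonium bromide
Conditions: PPh3·HBr, MeCN, reflux
Reagents that add atoms: triphenylphosphine hydrobromide [Br-].[PH+](c1ccccc1)(c1ccccc1)c1ccccc1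
Why: Acid-promoted substitution of the p-hydroxybenzylic OH by triphenylphosphine through the stabilised benzylic cation (quinone methide) gives the phosphonium salt with loss of water.

Step 7
Reactants: 9 3-(benzyloxy)-2-hydroxybenzaldehyde, 11 (4-hydroxybenzyl)triphenylphosphonium bromide
Product: 13 2-(benzyloxy)-6-[2-(4-hydroxyphenyl)ethyl]phenol, via stilbene 12 (not isolated)
Conditions: LiN(SiMe3)2 (3.2 equiv), THF, 0 °C → 50 °C; aq HCl; then TsNHNH2, NaOAc, THF/H2O, reflux
Reagents that add atoms: none
Why: Wittig olefination with excess base, in which the benzylic ylide is made more nucleophilic by its para-oxide and should therefore still attack the salicylaldehyde phenoxide, followed by diimide reduction of the crude E/Z stilbene, which saturates the C=C bond without touching the benzyl ether.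

Step 8
Reactants: 7 (1S)-1-[3,4-bis(benzyloxy)-5-iodophenyl]-2-(3-bromophenyl)ethanol, 13 2-(benzyloxy)-6-[2-(4-hydroxyphenyl)ethyl]phenol
Product: 15 macrocyclic tri-O-benzyl ether of the target (benzyl on ring B O-3 and ring D O-4 and O-5, free (S)-carbinol), via seco ether 14 (not isolated)
Conditions: CuI (20 mol%), picolinic acid (40 mol%), K3PO4 (4 equiv), DMSO, 0.1 M, 70 °C, Ar; then added over 10 h to CuI (0.5 equiv), picolinic acid (1 equiv), K3PO4 in DMSO at 110 °C (final 2 mM)
Reagents that add atoms: none
Why: Both bonds should form by ligand-accelerated Ullmann diaryl ether synthesis, in which a picolinate-bound phenoxide of monovalent copper adds oxidatively to the aryl halide and the resulting aryl phenoxide of trivalent copper eliminates the diaryl ether. The closest known reaction types are the CuI/picolinic acid coupling of ortho-substituted phenols with aryl iodides and bromides and the intramolecular Ullmann closure of diaryl ether cyclophanes. The first, intermolecular coupling joins the ring A oxygen to C-3 of ring D and gives 14; the second closes the 18-membered ring by intramolecular C(aryl)–O coupling of the ring B C-2 oxygen with C-1 of ring C. No stereocentre is formed: the (S)-carbinol of 7 has no acidic α-hydrogen, its alkoxide should not compete under these phenol-selective conditions, and it is carried through unchanged. The step needs the right pairing, and both preferences point the same way: the unhindered ring A phenoxide and the C–I bond are the fast partners at 70 °C, whereas the 2,6-disubstituted ring B phenoxide and the C–Br bond need 110 °C. Slow addition into the hot catalyst keeps 14 dilute, so that ring closure should beat oligomerisation.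

Step 9
Reactants: 15 macrocyclic tri-O-benzyl ether
Product: 16 CNP0333307.1, the (S)-carbinol
Conditions: H2 (1 atm), 10% Pd/C, NaHCO3 (solid), EtOAc/EtOH, rt
Reagents that add atoms: none
Why: Hydrogenolysis of the three aryl benzyl ethers over Pd/C in an acid-free medium should be much faster than cleavage of the secondary benzylic C–OH bond, as in the O-debenzylation of para-benzyloxy benzylic carbinols of lignin model compounds, and the neutral conditions avoid ionising the p-hydroxybenzylic carbinol, so the stereocentre stays as set.

Compound list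
1 | 5-iodovanillin (4-hydroxy-3-iodo-5-methoxybenzaldehyde) | O=Cc1cc(I)c(O)c(OC)c1 | starting material
2 | 3,4-dihydroxy-5-iodobenzaldehyde | O=Cc1cc(I)c(O)c(O)c1 | intermediate
3 | 3,4-bis(benzyloxy)-5-iodobenzaldehyde | O=Cc1cc(I)c(OCc2ccccc2)c(OCc2ccccc2)c1 | intermediate
4 | (3-bromobenzyl)zinc bromide | Br[Zn]Cc1cccc(Br)c1 | starting material
5 | racemic 1-[3,4-bis(benzyloxy)-5-iodophenyl]-2-(3-bromophenyl)ethanol, not isolated | OC(Cc1cccc(Br)c1)c1cc(I)c(OCc2ccccc2)c(OCc2ccccc2)c1 | intermediate
6 | 1-[3,4-bis(benzyloxy)-5-iodophenyl]-2-(3-bromophenyl)ethanone | O=C(Cc1cccc(Br)c1)c1cc(I)c(OCc2ccccc2)c(OCc2ccccc2)c1 | intermediate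
7 | (1S)-1-[3,4-bis(benzyloxy)-5-iodophenyl]-2-(3-bromophenyl)ethanol | O[C@@H](Cc1cccc(Br)c1)c1cc(I)c(OCc2ccccc2)c(OCc2ccccc2)c1 | intermediate
8 | 2,3-dihydroxybenzaldehyde | O=Cc1cccc(O)c1O | starting material
9 | 3-(benzyloxy)-2-hydroxybenzaldehyde | O=Cc1cccc(OCc2ccccc2)c1O | intermediate
10 | 4-hydroxybenzyl alcohol | OCc1ccc(O)cc1 | starting material
11 | (4-hydroxybenzyl)triphenylphosphonium bromide | Oc1ccc(cc1)C[P+](c1ccccc1)(c1ccccc1)c1ccccc1.[Br-] | intermediate
12 | 4-[2-(3-benzyloxy-2-hydroxyphenyl)ethenyl]phenol (E/Z mixture), not isolated | Oc1ccc(cc1)C=Cc1cccc(OCc2ccccc2)c1O | intermediate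
13 | 2-(benzyloxy)-6-[2-(4-hydroxyphenyl)ethyl]phenol | Oc1ccc(cc1)CCc1cccc(OCc2ccccc2)c1O | intermediate
14 | (1S)-1-[3,4-bis(benzyloxy)-5-{4-[2-(3-benzyloxy-2-hydroxyphenyl)ethyl]phenoxy}phenyl]-2-(3-bromophenyl)ethanol (seco ether), not isolated | O[C@@H](Cc1cccc(Br)c1)c1cc(Oc2ccc(CCc3cccc(OCc4ccccc4)c3O)cc2)c(OCc2ccccc2)c(OCc2ccccc2)c1 | intermediate
15 | 18-membered macrocyclic tri-O-benzyl ether: target 16 with benzyl ethers at ring B O-3 and at ring D O-4 and O-5, free (S)-carbinol | C(c1ccccc1)Oc1cc2cc(c1OCc1ccccc1)Oc1ccc(cc1)CCc1cccc(OCc3ccccc3)c1Oc1cccc(c1)C[C@@H]2O | intermediate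
16 | CNP0333307.1, (S)-carbinol on the carbon bound to ring D | Oc1cc2cc(c1O)Oc1ccc(cc1)CCc1cccc(O)c1Oc1cccc(c1)C[C@@H]2O | target

Total step count: 9. Longest linear sequence: 6 (steps 1, 2, 3, 4, 8, 9); steps 5 to 7 form the second branch.

Steps most likely to fail

Step 8 (twofold C–O coupling). The ring A phenoxide may attack the C–Br bond of ring C instead of the C–I bond of ring D, or the hindered ring B phenoxide of 14 may lose to oligomerisation and hydrodehalogenation at high dilution. Fallback: the two ether bonds are made one after the other with monophenols and the ring is closed at the ring A–ring B bridge by metathesis. Setting out from 7, coupling with 4-hydroxybenzaldehyde at the C–I bond (CuI, picolinic acid, K3PO4, DMSO, 70 °C) should give 4-{2,3-bis(benzyloxy)-5-[(1S)-2-(3-bromophenyl)-1-hydroxyethyl]phenoxy}benzaldehyde F1. Coupling of its C–Br bond with an excess of 9 at 110 °C should give the dialdehyde 2-(3-{(2S)-2-[3,4-bis(benzyloxy)-5-(4-formylphenoxy)phenyl]-2-hydroxyethyl}phenoxy)-3-(benzyloxy)benzaldehyde F2. Twofold Wittig methylenation (MePPh3Br, KOtBu, THF) should give the bis-styrene (1S)-1-[3,4-bis(benzyloxy)-5-(4-ethenylphenoxy)phenyl]-2-{3-[2-(benzyloxy)-6-ethenylphenoxy]phenyl}ethanol F3. Ring-closing metathesis (second-generation Grubbs catalyst, toluene, 80 °C, 2 mM) should give the macrocyclic stilbene F4, that is 15 with CH=CH in place of the CH2CH2 bridge. Diimide reduction (TsNHNH2, NaOAc) would return to the route at 15.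

Step 7 (Wittig olefination of two phenoxide partners). The aldehyde, deactivated as its ortho-phenoxide, may react too slowly with the ylide, and the doubly anionic ylide may decompose first. Fallback: a Heck arylation in place of the olefination. Setting out from 9, methylenation (MePPh3Br, KOtBu, THF) should give 2-(benzyloxy)-6-ethenylphenol F5. Heck coupling with 4-iodophenol (Pd(OAc)2, P(o-tol)3, Et3N, DMF, 90 °C) should give the (E)-stilbene 12, which the diimide reduction of step 7 would convert into 13.

Step 9 (final hydrogenolysis). Once the para-phenol of ring D is free, reduction may go on to cleave the benzylic C–OH bond. Fallback: the carbinol is masked during the hydrogenolysis. Setting out from 15, silylation (tBuMe2SiOTf, 2,6-lutidine, CH2Cl2, −78 °C) should give the tert-butyldimethylsilyl ether of 15 F6. Hydrogenolysis (H2, 10% Pd/C, EtOAc) should give the triphenol silyl ether F7. Buffered fluoride (Bu4NF/AcOH, THF, 0 °C) would return to the route at 16.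

Further compounds
F1 | step 8 | 4-{2,3-bis(benzyloxy)-5-[(1S)-2-(3-bromophenyl)-1-hydroxyethyl]phenoxy}benzaldehyde | O[C@@H](Cc1cccc(Br)c1)c1cc(Oc2ccc(C=O)cc2)c(OCc2ccccc2)c(OCc2ccccc2)c1
F2 | step 8 | 2-(3-{(2S)-2-[3,4-bis(benzyloxy)-5-(4-formylphenoxy)phenyl]-2-hydroxyethyl}phenoxy)-3-(benzyloxy)benzaldehyde | O[C@@H](Cc1cccc(Oc2c(C=O)cccc2OCc2ccccc2)c1)c1cc(Oc2ccc(C=O)cc2)c(OCc2ccccc2)c(OCc2ccccc2)c1
F3 | step 8 | (1S)-1-[3,4-bis(benzyloxy)-5-(4-ethenylphenoxy)phenyl]-2-{3-[2-(benzyloxy)-6-ethenylphenoxy]phenyl}ethanol | O[C@@H](Cc1cccc(Oc2c(C=C)cccc2OCc2ccccc2)c1)c1cc(Oc2ccc(C=C)cc2)c(OCc2ccccc2)c(OCc2ccccc2)c1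
F4 | step 8 | macrocyclic stilbene: 15 with CH=CH in place of the CH2CH2 bridge between ring A and ring B (E/Z mixture), (S)-carbinol | C(c1ccccc1)Oc1cc2cc(c1OCc1ccccc1)Oc1ccc(cc1)C=Cc1cccc(OCc3ccccc3)c1Oc1cccc(c1)C[C@@H]2O
F5 | step 7 | 2-(benzyloxy)-6-ethenylphenol | C=Cc1cccc(OCc2ccccc2)c1O
F6 | step 9 | tert-butyldimethylsilyl ether of the (S)-carbinol of 15 | C(c1ccccc1)Oc1cc2cc(c1OCc1ccccc1)Oc1ccc(cc1)CCc1cccc(OCc3ccccc3)c1Oc1cccc(c1)C[C@@H]2O[Si](C)(C)C(C)(C)C
F7 | step 9 | tert-butyldimethylsilyl ether of the (S)-carbinol of 16 (triphenol) | Oc1cc2cc(c1O)Oc1ccc(cc1)CCc1cccc(O)c1Oc1cccc(c1)C[C@@H]2O[Si](C)(C)C(C)(C)C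
A1 | direct plan | open bromo ketone, 1-{3-[4-(2-{2-(3-bromophenoxy)-3-methoxyphenyl}ethyl)phenoxy]-4,5-dimethoxyphenyl}ethanone | CC(=O)c1cc(OC)c(OC)c(c1)Oc1ccc(cc1)CCc1cccc(OC)c1Oc1cccc(Br)c1
A2 | direct plan | 18-membered macrocyclic ketone tri-O-methyl ether | COc1cc2cc(c1OC)Oc1ccc(cc1)CCc1cccc(OC)c1Oc1cccc(c1)CC2=O
A3 | direct plan | macrocyclic ketone triphenol | Oc1cc2cc(c1O)Oc1ccc(cc1)CCc1cccc(O)c1Oc1cccc(c1)CC2=O
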